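Our vessel is closed, stirred and isothermal, and your two flasks differ in their free catalyst and their time, so here is our quick number to set beside your forecast.

| setting | Tuesday's | Thursday's | alder | elm |
|---|---|---|---|---|
| substrate | 0.050 M | 0.050 M | 0.050 M | 0.050 M |
| partner | 0.075 M | 0.075 M | 0.0750 M | 0.0750 M |
| free catalyst | 100 µM | 190 µM | 75 µM | 150 µM |
| remark | run made earlier | run made earlier |  |  |
| time |  |  | 40 min | 20 min |

- Tuesday's (time / min: product / %, substrate / %): 3.00: 2.3, 82.3; 6.00: 6.2, 76.0; 8.00: 12.7, 70.0; 12.0: 16.7, 64.6; 15.0: 21.0, 61.5; 20.0: 27.5, 53.4
- Thursday's (time / min: product / %, substrate / %): 3.00: 8.6, 73.7; 6.00: 14.8, 66.5; 8.00: 21.4, 60.2; 12.0: 30.8, 49.0; 15.0: 38.4, 45.5; 20.0: 48.3, 36.1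

(readings scatter by 1 percentage point)

- the flask that ends with the higher amount of product, in percent of the substrate charged, or "neither" when 2 percentage points or less lies between them (alder / elm / neither)
- final product, as a percentage of the substrate charged, in alder
- final product, as a percentage of the substrate charged, in elm

- on the list of suspects stand: free catalyst + open intermediate <-> catalyst intermediate; substrate + free catalyst <-> free catalyst + open intermediate; partner + catalyst intermediate -> free catalyst + product

Even Thursday's c(free catalyst) of 190 µM is 0.380 % of c(substrate), and because the catalyst forms can therefore hold hardly any of the substrate, we expect that, with the substrate and partner charges held as in these runs, more catalyst simply runs the same curve faster. We therefore reckon alder's 30.0 min of Tuesday time, meaning c(free catalyst) multiplied by the time and divided by Tuesday's c(free catalyst). One pair of readings fits this: Thursday at 8.00 min counts 15.2 min of Tuesday time and shows 21.4 % product, while Tuesday at 15.0 min shows 21.0 %.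

Elm also comes to 30.0 min, so we expect a tie. Thursday's last two readings stand at 28.5 min and 38.0 min of Tuesday time, and between them we read 40.0 % product. Your forecast says neither, with 39.5 % in alder and 39.5 % in elm, reasoning that “so they should end equal”. Our number differs from it by 0.50 percentage points, against a scatter of 1 point.

The simulation gives 39.9 % in alder and 39.9 % in elm, so the answer is neither.

    free catalyst + open intermediate ⇌ catalyst intermediate (K = 940 /M, k = 33000 /M/min)
    substrate + free catalyst ⇌ free catalyst + open intermediate (K = 0.880, k = 2800 /M/min)
    partner + catalyst intermediate → free catalyst + product (k = 120 /M/min)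

Alder and elm stand at the same 30.0 min of Tuesday time and tie as the forecast said; with elm's other charges and time held, raising elm's c(partner) to 0.0853 M moves elm's product by 5 points, against a margin of 2 points. The neighbour of alder, charged with 45.0 µM of free catalyst and run for 40 min, counts 18.0 min of Tuesday time, and between Tuesday's readings at 15.0 min and 20.0 min that reads as 24.9 % product. The simulated neighbour ends with 25.1 % product.

(The numbers in the tables are calculated for an exercise; scatter was added.)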